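The data were computed for an exercise; scatter was added.

The target slows far short of the charge in the ochre run, which reads 0.0439 M at 41 min and 0.0462 M at 59 min, less than the 0.120 M of starting material charged. That shape suggests catalyst deactivation, so it pays to follow the share of starting material left unturned, not the share made. If turning is first order in starting material and turning and dying both follow the living catalyst, then at a fixed charge of coupling partner each unit of catalyst charged lowers the logarithm of that share by a fixed step.

in all of them: starting material 0.120 M
- ochre: coupling partner 0.240 M; free catalyst 0.00960 M
- violet: coupling partner 0.240 M; free catalyst 0.0290 M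
- red: coupling partner 0.360 M; free catalyst 0.00960 M
- green: coupling partner 0.120 M; free catalyst 0.00320 M; time 59 min

| run | time / min | [target] / M |
|---|---|---|
| ochre run | 4.5 | 0.0116 |
| ochre run | 14 | 0.0264 |
| ochre run | 26 | 0.0380 |
| ochre run | 41 | 0.0439 |
| ochre run | 59 | 0.0462 |
| violet run | 4.5 | 0.0324 |
| violet run | 14 | 0.0688 |
| violet run | 26 | 0.0878 |
| violet run | 41 | 0.0966 |
| violet run | 59 | 0.0994 |
| red run | 4.5 | 0.0144 |
| red run | 14 | 0.0322 |
| red run | 26 | 0.0427 |
| red run | 41 | 0.0472 |
| red run | 59 | 0.0482 |

(readings scatter by 6 × 10⁻⁴ M)

- Overall: starting material + coupling partner -> target, with free catalyst as catalyst.
- Constant volume, constant temperature.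
- Readings of a species count what is bound in complexes too.
- An order is taken over about fifteen percent of the charge, up and down.

- apparent order in [coupling partner] of the starting rate, round the charge of the ochre run (the rate where two percent of its starting material have turned into target)
- apparent order in [free catalyst] of the starting rate, round the charge of the ochre run (the rate where two percent of its starting material have turned into target)
- target in the green run at 59 min, as a share of the starting material charged

The step is the log-fall per catalyst, the logarithm of charge over amount left at the last reading, divided by the catalyst charged. Read from the ochre run:

log-fall per catalyst = 0.486 / 0.00960 M = 50.6 M⁻¹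

Multiplied by a flask's catalyst charge, it gives one dimensionless stopping number, and the share left at the stop is the exponential of minus that number. The red run reads 0.514 / 0.00960 M = 53.5 M⁻¹, and the violet run reads 60.8 M⁻¹, higher than the ochre run, so the step holds only roughly. For the green run:

stopping number = 0.162, target at the stop = 15.0%

One number is not enough: the question stands at 59 min, and the stop is a limit reckoned without a time. The remaining part of the log-fall shrinks at 0.0511 min⁻¹ in the ochre run and 0.0669 min⁻¹ in the red run, both read at 14 min. That is an order of 0.666 in coupling partner. The green run has half the partner of the ochre run, so my own reckoning is: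

shrinking rate = 0.0322 min⁻¹, part reached = 85.1%, target = 12.9%

The forecast gives 13.3% (11.3% to 15.5%), above this reckoning, with orders 0.62 in coupling partner and 1 in free catalyst. Its ground: “The plateau scales with catalyst, not coupling partner, so the catalyst is dying”.

The green run gives 12.5%, with orders 1.0 in free catalyst and 0.75 in coupling partner, the forecast's 0.62 lying below.

    free catalyst + starting material ⇌ catalyst-substrate complex, settled at all times (95.60 M⁻¹)
    catalyst-substrate complex + coupling partner ⇌ ternary complex, settled at all times (1.910 M⁻¹)
    ternary complex → target + free catalyst (1.176 min⁻¹)
    free catalyst + coupling partner → spent catalyst + coupling partner (1.254 M⁻¹ min⁻¹)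
    2 starting material ⇌ idle substrate dimer, settled at all times (34.20 M⁻¹)

Removing the passage of free catalyst, with coupling partner, into spent catalyst moves the readings by 62 times their scatter, as a root mean square. At 59 min the green run has a log-fall per catalyst of 41.7 M⁻¹, below the 50.6 M⁻¹ read from the ochre run.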